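## Retrosynthetic overview

1. The target is the C-4 salicylate of a 3,4-dihydroxy-octahydroazulene (a daucane diol). The ester is made last, from the diol and the acetonide of salicylic acid.
2. The C-6 methyl comes from a C-6 ester. The cis H-3a/C-4–O pair comes from syn hydroboration of a C3a=C4 alkene, while the ester shields C6=C7.
3. The seven-membered ring is disconnected at C5–C6 and C8–C8a. A rhodium carbenoid from methyl 2-diazobut-3-enoate cyclopropanates a 2-vinylcyclopentene, and the cis-divinylcyclopropane then undergoes Cope rearrangement, closing the ring at C8–C8a and setting the quaternary C-8a.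
4. Enabling feature: C6=C7 and the hydrated C3a=C4 unit (H-3a, O-4) flank the C-5 methylene. The seven-membered ring is therefore a latent cyclohepta-1,4-diene, the retron of this Cope rearrangement, with C8–C8a as the σ-bond between the two vinyl termini.
5. The five-membered ring with the C-3 carbinol comes from (S)-terpinen-4-ol by ozonolysis and aldol ring contraction. Ring order: cyclopentene (step 3), then cyclopropane and cycloheptadiene in one operation (step 6).

Key step: step 6

Remark: (S)-(+)-terpinen-4-ol (enantiopure) and 2,2-dimethyl-4H-1,3-benzodioxin-4-one are taken as purchasable; atom numbers are those of the azulene skeleton of the target (C-3 carbinol, C-3a ring-fusion CH, C-4 ester-bearing carbon, C-6/C-7 alkene, C-8a quaternary carbon).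

## Route

Step 1
Reactants: 1 (S)-terpinen-4-ol
Product: 2 (S)-triethyl{[4-methyl-1-(propan-2-yl)cyclohex-3-en-1-yl]oxy}silane
Conditions: Et3SiOTf, 2,6-lutidine, CH2Cl2, 0 °C → rt
Reagents that add atoms: triethylsilyl trifluoromethanesulfonate, CC[Si](CC)(CC)OS(=O)(=O)C(F)(F)F
Why: Silyl triflate/2,6-lutidine silylation, the standard method for hindered tertiary alcohols, masks the hydroxyl (needed against O–H insertion of the carbenoid in step 6) without touching the stereocentre or the alkene.

Step 2
Reactants: 2 (S)-triethyl{[4-methyl-1-(propan-2-yl)cyclohex-3-en-1-yl]oxy}silane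
Product: 4 (S)-6-oxo-3-(propan-2-yl)-3-[(triethylsilyl)oxy]heptanal, via secondary ozonide 3 (not isolated)
Conditions: O3, CH2Cl2, −78 °C; then PPh3, −78 °C → rt
Reagents that add atoms: ozone, [O-][O+]=O
Why: Ozonolysis (Criegee mechanism) cleaves the only C=C bond and reduction of the ozonide by the phosphine gives the 1,6-keto aldehyde; the silyl ether and the stereocentre are not involved.

Step 3
Reactants: 4 (S)-6-oxo-3-(propan-2-yl)-3-[(triethylsilyl)oxy]heptanal
Product: 5 (R)-2-methyl-5-(propan-2-yl)-5-[(triethylsilyl)oxy]cyclopent-1-ene-1-carbaldehyde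
Conditions: piperidine (0.3 equiv), AcOH (0.3 equiv), benzene, 25 → 60 °C
Reagents that add atoms: none
Why: Amine-catalysed intramolecular aldol condensation in its enamine mode: the aldehyde enamine adds 5-exo to the methyl ketone and loss of water gives the conjugated tetrasubstituted enal (the ring contraction known for keto aldehydes from 1-methylcyclohexenes), whereas hydroxide would give the regioisomeric acetylcyclopentene; the carbinol centre is untouched.

Step 4
Reactants: 5 (R)-2-methyl-5-(propan-2-yl)-5-[(triethylsilyl)oxy]cyclopent-1-ene-1-carbaldehyde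
Product: 6 (R)-triethyl{[2-ethenyl-3-methyl-1-(propan-2-yl)cyclopent-2-en-1-yl]oxy}silane
Conditions: Ph3PCH3Br, KOt-Bu, THF, 0 °C → rt
Reagents that add atoms: methyltriphenylphosphonium bromide, C[P+](c1ccccc1)(c1ccccc1)c1ccccc1.[Br-]
Why: Wittig methylenation with the unstabilised ylide converts the hindered, non-enolisable enal into the 1,3-diene under conditions that leave the silyl ether alone.

Step 5
Reactants: 7 methyl but-3-enoate
Product: 8 methyl 2-diazobut-3-enoate
Conditions: 4-acetamidobenzenesulfonyl azide, DBU, MeCN, 0 °C; extracted into cold hexanes and used at once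
Reagents that add atoms: 4-acetamidobenzenesulfonyl azide, CC(=O)Nc1ccc(cc1)S(=O)(=O)N=[N+]=[N-]
Why: Regitz diazo transfer to the methylene activated by both the ester and the vinyl group is the usual access to vinyldiazoacetates; 8 is kept cold and used at once because it cyclises to a pyrazole on standing.

Step 6
Reactants: 6 (R)-triethyl{[2-ethenyl-3-methyl-1-(propan-2-yl)cyclopent-2-en-1-yl]oxy}silane; 8 methyl 2-diazobut-3-enoate (2.5 equiv)
Product: 10 methyl (3R,8aR)-8a-methyl-3-(propan-2-yl)-3-[(triethylsilyl)oxy]-1,2,3,5,8,8a-hexahydroazulene-6-carboxylate, via cis-divinylcyclopropane 9 (not isolated)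
Conditions: Rh2(S-DOSP)4 (1 mol%), hexanes, −40 °C → rt, slow addition of 8; then toluene, 90 °C
Reagents that add atoms: none
Why: The dirhodium tetraprolinate (divalent rhodium) turns 8 into a donor/acceptor vinylcarbenoid that cyclopropanates only the monosubstituted vinyl group of 6 (the tetrasubstituted ring alkene is inert), with the carbenoid vinyl group cis to the cyclopentenyl group, giving 9; Cope rearrangement of 9 through the endo boat transition state then breaks the C4–C6 cyclopropane bond and forms the C8–C8a bond. The closest known reaction type is the tandem cyclopropanation/Cope rearrangement (formal 4+3 cycloaddition) of vinyldiazoacetates with dienes, including 1-vinylcycloalkenes whose fully substituted terminus becomes an angular quaternary carbon. The three-membered ring closes by concerted (2+1) addition of the carbenoid, and the seven-membered ring by the [3,3]-sigmatropic shift, a 3 → 7 ring enlargement completed by the C8–C8a bond. C-8a, the only new stereocentre of 10, is set by chirality transfer: the boat geometry lets the vinyl terminus reach only one face of the ring alkene, and that face is fixed by the (1S,2S) configuration of 9, hence by the catalyst, taken as the S-series by analogy with the sense of induction of this catalyst family with monosubstituted alkenes. The step needs regioselection between the two alkenes of 6 (secured by their substitution), cis-selective cyclopropanation (inherent to donor/acceptor carbenoids), carbenoid rather than vinylogous reactivity (hydrocarbon solvent, methyl ester), and a Cope rearrangement onto a terminus whose methyl group points into the boat, which is why the mixture is heated after the addition.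

Step 7
Reactants: 10 methyl (3R,8aR)-8a-methyl-3-(propan-2-yl)-3-[(triethylsilyl)oxy]-1,2,3,5,8,8a-hexahydroazulene-6-carboxylate
Product: 12 methyl (3R,3aS,4S,8aR)-4-hydroxy-8a-methyl-3-(propan-2-yl)-3-[(triethylsilyl)oxy]-1,2,3,3a,4,5,8,8a-octahydroazulene-6-carboxylate, via alkylborane 11 (not isolated)
Conditions: BH3·THF, THF, 0 °C → rt; then H2O2, aq. NaOAc, 0 °C
Reagents that add atoms: hydrogen peroxide, OO (oxygen at C-4); borane–tetrahydrofuran, B.C1CCOC1 (boron of 11 only)
Why: Hydroboration–oxidation: borane adds to the electron-rich trisubstituted C3a=C4 alkene (C6=C7 is deactivated by the ester) with boron at the less substituted C-4 and hydrogen at C-3a, syn and from the face opposite the C-8a methyl and the C-3 silyloxy group, so that H-3a and the C-4 oxygen end up cis to each other and trans to the angular methyl after oxidation with retention.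

Step 8
Reactants: 12 methyl (3R,3aS,4S,8aR)-4-hydroxy-8a-methyl-3-(propan-2-yl)-3-[(triethylsilyl)oxy]-1,2,3,3a,4,5,8,8a-octahydroazulene-6-carboxylate
Product: 13 (3R,3aS,4S,8aR)-6-(hydroxymethyl)-8a-methyl-3-(propan-2-yl)-3-[(triethylsilyl)oxy]-1,2,3,3a,4,5,8,8a-octahydroazulen-4-ol
Conditions: i-Bu2AlH (4 equiv), CH2Cl2, −78 → 0 °C; aq. KNaC4H4O6 (potassium sodium tartrate) work-up
Reagents that add atoms: none
Why: 1,2-Reduction of the conjugated ester by the aluminium hydride gives the primary allylic alcohol; the silyl ether, the alkene and all stereocentres are unaffected.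

Step 9
Reactants: 13 (3R,3aS,4S,8aR)-6-(hydroxymethyl)-8a-methyl-3-(propan-2-yl)-3-[(triethylsilyl)oxy]-1,2,3,3a,4,5,8,8a-octahydroazulen-4-ol
Product: 14 (3R,3aS,4S,8aR)-6-(chloromethyl)-8a-methyl-3-(propan-2-yl)-3-[(triethylsilyl)oxy]-1,2,3,3a,4,5,8,8a-octahydroazulen-4-ol
Conditions: N-chlorosuccinimide, Me2S, CH2Cl2, −20 → 0 °C
Reagents that add atoms: N-chlorosuccinimide, ClN1C(=O)CCC1=O
Why: Corey–Kim chlorination: only the allylic alkoxysulfonium ion is displaced by chloride under these base-free conditions, while the one formed at the secondary C-4 hydroxyl returns the alcohol on work-up.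

Step 10
Reactants: 14 (3R,3aS,4S,8aR)-6-(chloromethyl)-8a-methyl-3-(propan-2-yl)-3-[(triethylsilyl)oxy]-1,2,3,3a,4,5,8,8a-octahydroazulen-4-ol
Product: 15 (3R,3aS,4S,8aR)-6,8a-dimethyl-3-(propan-2-yl)-3-[(triethylsilyl)oxy]-1,2,3,3a,4,5,8,8a-octahydroazulen-4-ol
Conditions: LiEt3BH (3 equiv), THF, 0 °C → rt
Reagents that add atoms: none
Why: SN2 displacement of the primary allylic chloride by the borohydride gives the C-6 methyl group without allylic transposition; the first equivalent is consumed by the free hydroxyl.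

Step 11
Reactants: 15 (3R,3aS,4S,8aR)-6,8a-dimethyl-3-(propan-2-yl)-3-[(triethylsilyl)oxy]-1,2,3,3a,4,5,8,8a-octahydroazulen-4-ol
Product: 16 (3R,3aS,4S,8aR)-6,8a-dimethyl-3-(propan-2-yl)-1,2,3,3a,4,5,8,8a-octahydroazulene-3,4-diol
Conditions: n-Bu4NF, THF, rt → 40 °C
Reagents that add atoms: none
Why: Fluoride cleaves the tertiary silyl ether; no other fluoride- or base-sensitive group is present, and removing silicon now prevents silyl migration to the C-4 alkoxide in step 12.

Step 12
Reactants: 16 (3R,3aS,4S,8aR)-6,8a-dimethyl-3-(propan-2-yl)-1,2,3,3a,4,5,8,8a-octahydroazulene-3,4-diol; 17 2,2-dimethyl-4H-1,3-benzodioxin-4-one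
Product: 18 (3R,3aS,4S,8aR)-3-hydroxy-6,8a-dimethyl-3-(propan-2-yl)-1,2,3,3a,4,5,8,8a-octahydroazulen-4-yl 2-hydroxybenzoate
Conditions: NaN(SiMe3)2 (1.2 equiv), THF, 0 °C → rt; aq. NH4Cl
Reagents that add atoms: none
Why: Alkoxide transesterification of the salicylate acetonide: the secondary C-4 alkoxide attacks the ring carbonyl, acetone is expelled and the phenoxide is protonated on work-up, while the tertiary C-3 hydroxyl is too hindered to compete and the C-4 configuration is kept because its C–O bond is not broken.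

## Compound list

1 | (S)-terpinen-4-ol, (S)-4-methyl-1-(propan-2-yl)cyclohex-3-en-1-ol | CC1=CC[C@](O)(C(C)C)CC1 | starting material
2 | (S)-triethyl{[4-methyl-1-(propan-2-yl)cyclohex-3-en-1-yl]oxy}silane | CC1=CC[C@](O[Si](CC)(CC)CC)(C(C)C)CC1 | intermediate
3 | secondary ozonide of 2, 1-methyl-4-(propan-2-yl)-4-[(triethylsilyl)oxy]-7,8,9-trioxabicyclo[4.2.1]nonane (ozonide diastereomers) | CC12CC[C@@](O[Si](CC)(CC)CC)(C(C)C)CC(OO1)O2 | intermediate (not isolated)
4 | (S)-6-oxo-3-(propan-2-yl)-3-[(triethylsilyl)oxy]heptanal | CC(=O)CC[C@@](O[Si](CC)(CC)CC)(C(C)C)CC=O | intermediate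
5 | (R)-2-methyl-5-(propan-2-yl)-5-[(triethylsilyl)oxy]cyclopent-1-ene-1-carbaldehyde | O=CC1=C(C)CC[C@@]1(O[Si](CC)(CC)CC)C(C)C | intermediate
6 | (R)-triethyl{[2-ethenyl-3-methyl-1-(propan-2-yl)cyclopent-2-en-1-yl]oxy}silane | C=CC1=C(C)CC[C@@]1(O[Si](CC)(CC)CC)C(C)C | intermediate
7 | methyl but-3-enoate | COC(=O)CC=C | starting material
8 | methyl 2-diazobut-3-enoate | COC(=O)C(=[N+]=[N-])C=C | intermediate
9 | methyl (1S,2S)-1-ethenyl-2-{(5R)-2-methyl-5-(propan-2-yl)-5-[(triethylsilyl)oxy]cyclopent-1-en-1-yl}cyclopropane-1-carboxylate | COC(=O)[C@]1(C=C)C[C@H]1C2=C(C)CC[C@@]2(O[Si](CC)(CC)CC)C(C)C | intermediate (not isolated)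
10 | methyl (3R,8aR)-8a-methyl-3-(propan-2-yl)-3-[(triethylsilyl)oxy]-1,2,3,5,8,8a-hexahydroazulene-6-carboxylate | COC(=O)C1=CC[C@@]2(C)CC[C@@](O[Si](CC)(CC)CC)(C(C)C)C2=CC1 | intermediate
11 | methyl (3R,3aR,4S,8aR)-4-boranyl-8a-methyl-3-(propan-2-yl)-3-[(triethylsilyl)oxy]-1,2,3,3a,4,5,8,8a-octahydroazulene-6-carboxylate (same spatial arrangement as 12) | COC(=O)C1=CC[C@@]2(C)CC[C@@](O[Si](CC)(CC)CC)(C(C)C)[C@@H]2[C@@H](B)C1 | intermediate (not isolated)
12 | methyl (3R,3aS,4S,8aR)-4-hydroxy-8a-methyl-3-(propan-2-yl)-3-[(triethylsilyl)oxy]-1,2,3,3a,4,5,8,8a-octahydroazulene-6-carboxylate | COC(=O)C1=CC[C@@]2(C)CC[C@@](O[Si](CC)(CC)CC)(C(C)C)[C@@H]2[C@@H](O)C1 | intermediate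
13 | (3R,3aS,4S,8aR)-6-(hydroxymethyl)-8a-methyl-3-(propan-2-yl)-3-[(triethylsilyl)oxy]-1,2,3,3a,4,5,8,8a-octahydroazulen-4-ol | OCC1=CC[C@@]2(C)CC[C@@](O[Si](CC)(CC)CC)(C(C)C)[C@@H]2[C@@H](O)C1 | intermediate
14 | (3R,3aS,4S,8aR)-6-(chloromethyl)-8a-methyl-3-(propan-2-yl)-3-[(triethylsilyl)oxy]-1,2,3,3a,4,5,8,8a-octahydroazulen-4-ol | ClCC1=CC[C@@]2(C)CC[C@@](O[Si](CC)(CC)CC)(C(C)C)[C@@H]2[C@@H](O)C1 | intermediate
15 | (3R,3aS,4S,8aR)-6,8a-dimethyl-3-(propan-2-yl)-3-[(triethylsilyl)oxy]-1,2,3,3a,4,5,8,8a-octahydroazulen-4-ol | CC1=CC[C@@]2(C)CC[C@@](O[Si](CC)(CC)CC)(C(C)C)[C@@H]2[C@@H](O)C1 | intermediate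
16 | (3R,3aS,4S,8aR)-6,8a-dimethyl-3-(propan-2-yl)-1,2,3,3a,4,5,8,8a-octahydroazulene-3,4-diol | CC1=CC[C@@]2(C)CC[C@@](O)(C(C)C)[C@@H]2[C@@H](O)C1 | intermediate
17 | 2,2-dimethyl-4H-1,3-benzodioxin-4-one | CC1(C)OC(=O)c2ccccc2O1 | starting material
18 | (3R,3aS,4S,8aR)-3-hydroxy-6,8a-dimethyl-3-(propan-2-yl)-1,2,3,3a,4,5,8,8a-octahydroazulen-4-yl 2-hydroxybenzoate | CC1=CC[C@@]2(C)CC[C@@](O)(C(C)C)[C@@H]2[C@@H](OC(=O)c2ccccc2O)C1 | target

## Step count

Total steps: 12. Longest linear sequence: 11 steps (1 to 18 through steps 1–4 and 6–12); step 5 is a one-step side branch.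

## Steps most likely to fail

**Step 6.** Three things may go wrong:
- The carbenoid may be consumed at its unsubstituted vinyl terminus, or by self-reaction of 8, before it meets the hindered diene.
- The Cope rearrangement onto the fully substituted terminus may be slow enough for 9 to epimerise, which would erode control at C-8a.
- The sense of induction may be opposite to the one assumed; in that case alone, the mirror-image catalyst Rh2(R-DOSP)4 corrects it without a change of route.

The fallback closes the seven-membered ring by ring-closing metathesis and makes the C8–C8a bond by an anionic oxy-Cope rearrangement. It sets out from 5 and comes back at 16.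
- 5 is desilylated with n-Bu4NF in THF to (R)-5-hydroxy-2-methyl-5-(propan-2-yl)cyclopent-1-ene-1-carbaldehyde F1.
- CH2=CHCH2MgBr in THF at −78 °C adds 1,2 to give 1-[(5R)-5-hydroxy-2-methyl-5-(propan-2-yl)cyclopent-1-en-1-yl]but-3-en-1-ol F2.
- KH and 18-crown-6 in THF (0 → 40 °C) trigger the oxy-Cope rearrangement of the dialkoxide. The C-3 oxygen is an alkoxide here and cannot be expelled from the resulting enolate. A cold acetic acid quench gives (1R,2R,5R)-5-hydroxy-2-methyl-5-(propan-2-yl)-2-(prop-2-en-1-yl)cyclopentane-1-carbaldehyde F3, whose formyl group should settle cis to the hydroxyl.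
- CH2=C(CH3)CH2MgCl adds under chelation by the neighbouring alkoxide to give (1R,2S,3R)-2-[(1S)-1-hydroxy-3-methylbut-3-en-1-yl]-3-methyl-1-(propan-2-yl)-3-(prop-2-en-1-yl)cyclopentan-1-ol F4.
- Second-generation Grubbs catalyst RuCl2(=CHPh)(PCy3)(H2IMes) in CH2Cl2 at 40 °C closes the C6=C7 bond and gives 16.
- This sequence relies on substrate control at C-8a and C-4, so unwanted diastereomers would be removed by chromatography.

**Step 7.** Borane may attack from the face of the C-8a methyl and silyloxy groups, because the isopropyl group crowds the wanted face. The cis-fused 3a,4-diastereomer would then accompany 12.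

The fallback replaces kinetic face selection by equilibration and a directed reduction. It sets out from 15, carried through steps 8–10 as the mixture with its C-3a/C-4 stereoisomers, and comes back at 16.
- Dess–Martin periodinane with NaHCO3 in CH2Cl2 oxidises the C-4 alcohols to (3R,8aR)-6,8a-dimethyl-3-(propan-2-yl)-3-[(triethylsilyl)oxy]-2,3,3a,5,8,8a-hexahydroazulen-4(1H)-one F5.
- HF·pyridine in THF removes the silyl group and lets C-3a equilibrate through the enol to the hydrogen-bonded trans-fused (3R,3aR,8aR)-3-hydroxy-6,8a-dimethyl-3-(propan-2-yl)-2,3,3a,5,8,8a-hexahydroazulen-4(1H)-one F6.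
- Me4NBH(OAc)3 in MeCN/AcOH at −20 °C (Evans–Saksena reduction) delivers hydride from the C-3 alkoxyborohydride to the carbonyl face on its own side, which gives the 4S alcohol 16.

**Step 3.** The aldehyde enamine may expel the β-silyloxy group instead of cyclising, or the ketone enol may attack the aldehyde and give the regioisomeric ring.

The fallback separates C–C bond formation from dehydration, so that the dehydration no longer runs through an enamine. It sets out from 4 and comes back at 5.
- (S)-Proline (20 mol%) in DMSO at room temperature is used only for the aldol addition. The product is isolated as (5R)-2-hydroxy-2-methyl-5-(propan-2-yl)-5-[(triethylsilyl)oxy]cyclopentane-1-carbaldehyde F7.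
- MsCl and Et3N in CH2Cl2 at −20 °C convert the new tertiary hydroxyl into (3R)-2-formyl-1-methyl-3-(propan-2-yl)-3-[(triethylsilyl)oxy]cyclopentyl methanesulfonate F8.
- DBU at 0 °C eliminates the mesylate by an E1cB pathway to give 5. The mesylate is by far the better leaving group of the two β-oxygen substituents.

## Further compounds

F1 | step 6 | (R)-5-hydroxy-2-methyl-5-(propan-2-yl)cyclopent-1-ene-1-carbaldehyde | O=CC1=C(C)CC[C@@]1(O)C(C)C
F2 | step 6 | 1-[(5R)-5-hydroxy-2-methyl-5-(propan-2-yl)cyclopent-1-en-1-yl]but-3-en-1-ol (both carbinol epimers) | C=CCC(O)C1=C(C)CC[C@@]1(O)C(C)C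
F3 | step 6 | (1R,2R,5R)-5-hydroxy-2-methyl-5-(propan-2-yl)-2-(prop-2-en-1-yl)cyclopentane-1-carbaldehyde | C=CC[C@@]1(C)CC[C@@](O)(C(C)C)[C@@H]1C=O
F4 | step 6 | (1R,2S,3R)-2-[(1S)-1-hydroxy-3-methylbut-3-en-1-yl]-3-methyl-1-(propan-2-yl)-3-(prop-2-en-1-yl)cyclopentan-1-ol | C=CC[C@@]1(C)CC[C@@](O)(C(C)C)[C@@H]1[C@@H](O)CC(C)=C
F5 | step 7 | (3R,8aR)-6,8a-dimethyl-3-(propan-2-yl)-3-[(triethylsilyl)oxy]-2,3,3a,5,8,8a-hexahydroazulen-4(1H)-one (C-3a epimers) | CC1=CC[C@@]2(C)CC[C@@](O[Si](CC)(CC)CC)(C(C)C)C2C(=O)C1
F6 | step 7 | (3R,3aR,8aR)-3-hydroxy-6,8a-dimethyl-3-(propan-2-yl)-2,3,3a,5,8,8a-hexahydroazulen-4(1H)-one | CC1=CC[C@@]2(C)CC[C@@](O)(C(C)C)[C@@H]2C(=O)C1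
F7 | step 3 | (5R)-2-hydroxy-2-methyl-5-(propan-2-yl)-5-[(triethylsilyl)oxy]cyclopentane-1-carbaldehyde (diastereomers at C-1 and C-2) | O=CC1C(C)(O)CC[C@@]1(O[Si](CC)(CC)CC)C(C)C
F8 | step 3 | (3R)-2-formyl-1-methyl-3-(propan-2-yl)-3-[(triethylsilyl)oxy]cyclopentyl methanesulfonate (diastereomers at C-1 and C-2) | O=CC1C(C)(OS(C)(=O)=O)CC[C@@]1(O[Si](CC)(CC)CC)C(C)C
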